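A direct plan would keep the benzene ring of 3,4-dibromobenzaldehyde A1 and build the pyrrole ring onto it.
It would nitrate A1 to 4,5-dibromo-2-nitrobenzaldehyde A2, and a nitroaldol addition with dehydration would give the dinitrostyrene 1,2-dibromo-4-nitro-5-[(E)-2-nitroethenyl]benzene A3.
Reductive cyclisation would give 5,6-dibromo-1H-indole A4, N-methylation would give 5,6-dibromo-1-methyl-1H-indole A5, and bromination at C3 would give the target.
Its weakest points would be:
- The nitration of A1 to A2 that places the nitrogen: its site rests only on the competing directing effects of two bromines and the aldehyde, so isomers would have to be removed at the very start, and no skeletal bond is built.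
- The nitroaldol, dehydration and reductive cyclisation run from A2 through A3 to A4: three operations, through a base-sensitive, polymerisable nitroalkene and a heterogeneous metal reduction, would be spent to close a single C–N bond of a very simple indole.
- The end of N-methylation to A5 and C3 bromination: two more steps that build nothing, so that four of six steps in one linear line would only adjust functional groups.

**Retrosynthetic overview**
- The benzenoid ring is cut at C3a–C4 and C7–C7a. The edge C4(H)–C5(Br)–C6(Br)–C7(H) is a 2,3-dibromosuccinaldehyde unit, carried as the cyclic bis-acetal 5. The remainder (N1–CH3, C2, C3–Br, C3a, C7a) is 3-bromo-1-methylpyrrole 3.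
- Ring order: the pyrrole ring is present from the first compound. The benzene ring is closed last, by an acid-mediated double Friedel–Crafts annulation with twofold elimination that should give the target directly.
- The design needs no nitration, no nitro chemistry and no reduction, and it uses or passes through none of A1, A2, A3, A4 and A5. The N-methyl group and all three bromines sit in the two fragments before they are joined, so no functionalisation follows the ring closure. The route is convergent, with three steps.

Key step: step 3

Assumption: dibromide 5 would be used as the mixture of diastereomers that the bromine addition gives; the target has no stereocentre, and the four sp3 centres of 5 are erased on aromatisation.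

Step 1
Reactants: 1 1-methyl-1H-pyrrole
Product: 3 3-bromo-1-methyl-1H-pyrrole, via 2-bromo-1-methylpyrrole 2 (not isolated)
Conditions: NBS (1.0 equiv), PBr3 (5 mol %), THF, −78 °C to 0 °C, dark; hexane, filtration, distillation under reduced pressure; stored cold over K2CO3
Reagents that add atoms: N-bromosuccinimide, O=C1CCC(=O)N1Br
Why: Electrophilic aromatic bromination should give the kinetic 2-bromide, and the traces of HBr that PBr3 provides should catalyse the acid-mediated migration of bromine (C-protonation and bromine transfer) to the thermodynamically preferred 3-position.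

Step 2
Reactants: 4 2,5-dimethoxy-2,5-dihydrofuran (commercial cis/trans mixture)
Product: 5 3,4-dibromo-2,5-dimethoxytetrahydrofuran (3,4-trans, mixture of diastereomers)
Conditions: Br2 (1.0 equiv), CH2Cl2, −20 °C to 0 °C, dark; cold aqueous Na2S2O3/NaHCO3 wash; used crude
Reagents that add atoms: bromine, BrBr
Why: Electrophilic anti addition of bromine to the isolated ring alkene through a bromonium ion should give the trans-dibromide, and the cold, buffered work-up should keep both acetals intact.

Step 3
Reactants: 3 3-bromo-1-methyl-1H-pyrrole; 5 3,4-dibromo-2,5-dimethoxytetrahydrofuran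
Product: 8 3,5,6-tribromo-1-methyl-1H-indole, via C5-alkylated pyrrole 6 (not isolated), via oxa-bridged tetrahydroindole 7 (not isolated)
Conditions: 5 (1.3 equiv), TfOH (20 mol %), ClCH2CH2Cl, 0 °C, slow addition of 3 over 2 h; then 60 °C; NaHCO3 quench; chromatography
Reagents that add atoms: none
Why: Acid should ionise one acetal carbon of 5 to an oxocarbenium ion that alkylates pyrrole 3 at its free α-carbon C5 to give 6; ionisation of the second acetal and attack of the adjacent β-carbon C4 should then close the six-membered carbocycle (intramolecular Friedel–Crafts closure through a six-membered transition state) to the oxa-bridged 7. Acid should open the oxygen bridge at C7 through the pyrrole-stabilised cation, loss of H-6 gives the vinyl bromide, and ionisation of the C4 hydroxyl with loss of H-5 and water aromatises the ring; both C–Br bonds should be kept because only oxygen leaving groups sit on the cation-stabilised carbons. The closest known reaction type is the acid-mediated benzannulation of pyrroles to indoles, and of indoles to carbazoles, with 2,5-dimethoxytetrahydrofuran or 2,5-hexanedione as four-carbon 1,4-dielectrophiles. No stereocentre remains, since the four sp3 carbons of 5 become the aromatic carbons C4 to C7. The selectivity needed is first attack at C5 and not at C2 of 3: C2 is shielded by the N-methyl group and the bromine, and a C2 adduct cannot close because C3 is blocked, so it should revert under acid or stay unproductive while the C5 adduct is drained irreversibly by aromatisation. Slow addition of 3 should keep pyrrole–pyrrole coupling low.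

**Compound list**
1 | 1-methyl-1H-pyrrole | Cn1cccc1 | starting material
2 | 2-bromo-1-methyl-1H-pyrrole | Cn1cccc1Br | intermediate
3 | 3-bromo-1-methyl-1H-pyrrole | Cn1ccc(Br)c1 | intermediate
4 | 2,5-dimethoxy-2,5-dihydrofuran (cis/trans mixture) | COC1C=CC(OC)O1 | starting material
5 | 3,4-dibromo-2,5-dimethoxytetrahydrofuran (3,4-trans, mixture of diastereomers) | COC1OC(OC)C(Br)C1Br | intermediate
6 | 4-bromo-2-(3,4-dibromo-5-methoxyoxolan-2-yl)-1-methyl-1H-pyrrole (mixture of diastereomers) | COC1OC(c2cc(Br)cn2C)C(Br)C1Br | intermediate
7 | 3,5,6-tribromo-1-methyl-4,5,6,7-tetrahydro-1H-4,7-epoxyindole (mixture of diastereomers) | Cn1cc(Br)c2c1C1OC2C(Br)C1Br | intermediate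
8 | 3,5,6-tribromo-1-methyl-1H-indole | Cn1cc(Br)c2cc(Br)c(Br)cc21 | target

Total step count: 3
Longest linear sequence: 2 (step 1 or step 2, then step 3)

**Steps most likely to fail**

1. Step 3 (benzannulation).
   - What may go wrong: the first alkylation may go to C2 of 3 and feed oligomerisation. The strong acid may move or remove the C3 bromine of 3 or of the product. Acetal 5 may lose methanol to bromofurans before it is trapped.
   - Fallback: it sets out from 5 and comes back at 8. The pyrrole partner would be commercial methyl 1-methyl-1H-pyrrole-3-carboxylate F1, whose ester is acid-stable and directs electrophiles to C5.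
   - Benzannulation with 5 (TfOH 1.5 equiv, ClCH2CH2Cl, rt to 60 °C) should give methyl 5,6-dibromo-1-methyl-1H-indole-3-carboxylate F2.
   - Saponification (LiOH, THF/MeOH/H2O, 50 °C) should give 5,6-dibromo-1-methyl-1H-indole-3-carboxylic acid F3.
   - Ipso-bromodecarboxylation (NBS 1.05 equiv, DMF, 0 °C to rt) should give 8, so the C3 bromine would enter last and never meet the strong acid.

2. Step 1 (bromination with bromine migration).
   - What may go wrong: incomplete migration from C2 to C3, or polybromination, would leave isomers that are hard to remove by distillation and that would carry through to isomeric indoles.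
   - Fallback: it sets out from 1 and comes back at 3. Acylation of 1 with trichloroacetyl chloride (Et2O, rt) should give 2,2,2-trichloro-1-(1-methyl-1H-pyrrol-2-yl)ethan-1-one F4.
   - The acyl group should direct NBS (THF, −10 °C) to C4, giving 1-(4-bromo-1-methyl-1H-pyrrol-2-yl)-2,2,2-trichloroethan-1-one F5.
   - Haloform cleavage (aqueous NaOH, then acid) should give 4-bromo-1-methyl-1H-pyrrole-2-carboxylic acid F6.
   - Protodecarboxylation (Ag2CO3 10 mol %, AcOH, DMSO, 120 °C) should deliver 3 as a single isomer.

3. Step 2 (bromine addition).
   - What may go wrong: HBr or methanol may be lost from the cyclic bis-acetal during addition, work-up or storage, with drift towards bromofurans.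
   - Fallback: it sets out from 3 and comes back at 8. The four-carbon unit would be brought in open-chain form: commercial (E)-1,1,4,4-tetramethoxybut-2-ene F7 with Br2 (CH2Cl2, 0 °C) should give meso-2,3-dibromo-1,1,4,4-tetramethoxybutane F8 by anti addition.
   - F8 would then be combined with 3 under the conditions of step 3 to give 8.

**Further compounds**
F1 | step 3 | methyl 1-methyl-1H-pyrrole-3-carboxylate | COC(=O)c1ccn(C)c1
F2 | step 3 | methyl 5,6-dibromo-1-methyl-1H-indole-3-carboxylate | COC(=O)c1cn(C)c2cc(Br)c(Br)cc12
F3 | step 3 | 5,6-dibromo-1-methyl-1H-indole-3-carboxylic acid | OC(=O)c1cn(C)c2cc(Br)c(Br)cc12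
F4 | step 1 | 2,2,2-trichloro-1-(1-methyl-1H-pyrrol-2-yl)ethan-1-one | Cn1cccc1C(=O)C(Cl)(Cl)Cl
F5 | step 1 | 1-(4-bromo-1-methyl-1H-pyrrol-2-yl)-2,2,2-trichloroethan-1-one | Cn1cc(Br)cc1C(=O)C(Cl)(Cl)Cl
F6 | step 1 | 4-bromo-1-methyl-1H-pyrrole-2-carboxylic acid | Cn1cc(Br)cc1C(=O)O
F7 | step 2 | (E)-1,1,4,4-tetramethoxybut-2-ene | COC(OC)/C=C/C(OC)OC
F8 | step 2 | meso-2,3-dibromo-1,1,4,4-tetramethoxybutane | COC(OC)[C@H](Br)[C@H](Br)C(OC)OC
A1 | direct plan | 3,4-dibromobenzaldehyde | O=Cc1ccc(Br)c(Br)c1
A2 | direct plan | 4,5-dibromo-2-nitrobenzaldehyde | O=Cc1cc(Br)c(Br)cc1[N+](=O)[O-]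
A3 | direct plan | 1,2-dibromo-4-nitro-5-[(E)-2-nitroethenyl]benzene | O=[N+]([O-])/C=C/c1cc(Br)c(Br)cc1[N+](=O)[O-]
A4 | direct plan | 5,6-dibromo-1H-indole | Brc1cc2cc[nH]c2cc1Br
A5 | direct plan | 5,6-dibromo-1-methyl-1H-indole | Cn1ccc2cc(Br)c(Br)cc21
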